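Salvianolic acid D is cut at the ring A–propenoate bond (Heck) and, decisively, at the C2–O bond of ring A, numbered C1 (CH2CO2H arm), C2 and C3 (hydroxyls), C6 (propenoate). The C2 oxygen lies ortho to the C1 acetic acid arm, so the arm's own carboxyl oxygen can be delivered to C2 by palladium-catalysed C–H lactonisation. One operation installs the hindered oxygen and masks it and the acid together as a five-membered benzofuranone. The precursor is 2-(2-bromo-5-methoxyphenyl)acetic acid, whose bromine blocks the other ortho site and later carries the (R)-danshensu acrylate.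

Key step: step 2

Remark on the chemistry: the 2-hydroxyphenylacetic acid unit of the target is assumed not to re-lactonise during a cold aqueous acidic work-up, since that closure needs dehydrating conditions.

Step 1
Reactants: 1 3-methoxyphenylacetic acid
Product: 2 2-(2-bromo-5-methoxyphenyl)acetic acid
Conditions: NBS (1.05 equiv), MeCN, 0 °C to rt, dark
Reagents that add atoms: N-bromosuccinimide, O=C1CCC(=O)N1Br
Why: Electrophilic aromatic bromination of an anisole goes para to the methoxy group, which here is also the less hindered ortho position of the acetic acid arm.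

Step 2
Reactants: 2 2-(2-bromo-5-methoxyphenyl)acetic acid
Product: 3 4-bromo-7-methoxybenzofuran-2(3H)-one
Conditions: Pd(OAc)2 (10 mol %), Ac-Gly-OH (30 mol %), PhI(OAc)2 (1.5 equiv), KOAc (2 equiv), t-BuOH, 80 °C
Reagents that add atoms: none
Why: Proposed new method: the potassium carboxylate of 2 binds divalent palladium, Ac-Gly-OH assists concerted metalation–deprotonation at C6 of the aryl ring to give a six-membered palladacycle, PhI(OAc)2 oxidises it to tetravalent palladium, and C(aryl)–O reductive elimination with the bound carboxylate releases 3 and divalent palladium. The closest known reaction type is this same palladium-catalysed C–H lactonisation of α,α-disubstituted arylacetic acids to benzofuranones; what is new is the CH2 arm, whose ortho-palladation is itself well known from carboxylate-directed olefination and iodination of phenylacetic acids. The one ring closed is the five-membered lactone, formed by a reductive elimination that contracts the six-membered palladacycle and joins the carboxyl oxygen to C6. No stereocentre is created. Site selectivity is required and is secured by the bromine on the other ortho carbon, which leaves C6–H as the only directed site, while the flanking methoxy group acidifies that C–H and the ortho bromine tilts the arm toward it in place of a gem-dialkyl effect. Lactone formation over ortho-acetoxylation is sought through the amino acid ligand and t-BuOH as solvent, and the C–Br bond stays intact because no zerovalent palladium arises under the oxidising conditions.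

Step 3
Reactants: 4 (R)-danshensu
Product: 5 benzyl (R)-3-[3,4-bis(benzyloxy)phenyl]-2-hydroxypropanoate
Conditions: BnBr (3.3 equiv), K2CO3 (3.5 equiv), DMF, rt, N2
Reagents that add atoms: benzyl bromide, BrCc1ccccc1
Why: Williamson-type O-alkylation under carbonate benzylates only the carboxylate and the two phenoxides, leaving the non-acidic secondary alcohol free and the stereocentre untouched.

Step 4
Reactants: 5 benzyl (R)-3-[3,4-bis(benzyloxy)phenyl]-2-hydroxypropanoate; 6 acryloyl chloride
Product: 7 benzyl (R)-2-(acryloyloxy)-3-[3,4-bis(benzyloxy)phenyl]propanoate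
Conditions: Et3N (1.5 equiv), BHT (cat.), CH2Cl2, 0 °C
Reagents that add atoms: none
Why: O-Acylation of the only free hydroxyl with an acid chloride and amine base forms the ester without breaking any bond at the stereocentre, so the (R) configuration is retained.

Step 5
Reactants: 3 4-bromo-7-methoxybenzofuran-2(3H)-one; 7 benzyl (R)-2-(acryloyloxy)-3-[3,4-bis(benzyloxy)phenyl]propanoate
Product: 8 benzyl (R)-3-[3,4-bis(benzyloxy)phenyl]-2-{[(E)-3-(7-methoxy-2-oxo-2,3-dihydrobenzofuran-4-yl)prop-2-enoyl]oxy}propanoate
Conditions: Pd2(dba)3 (2 mol %), [(t-Bu)3PH]BF4 (8 mol %), Cy2NMe (1.2 equiv), 1,4-dioxane, 25–45 °C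
Reagents that add atoms: none
Why: Mizoroki–Heck reaction (oxidative addition of the aryl bromide to zerovalent palladium, syn insertion of the acrylate, syn β-hydride elimination) should give the (E)-cinnamate, and the hindered non-nucleophilic amine at low temperature is chosen to spare the aryl lactone and the α-acyloxy ester stereocentre.

Step 6
Reactants: 8 benzyl (R)-3-[3,4-bis(benzyloxy)phenyl]-2-{[(E)-3-(7-methoxy-2-oxo-2,3-dihydrobenzofuran-4-yl)prop-2-enoyl]oxy}propanoate
Product: 10 salvianolic acid D, via lactone triol acid 9 (not isolated)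
Conditions: BBr3 (8 equiv), C6HMe5 (5 equiv), CH2Cl2, −78 to 0 °C; H2O quench; then NaHCO3, degassed THF–H2O, rt, argon; then 1 M HCl to pH 2, 0 °C
Reagents that add atoms: water, O
Why: Lewis acid ether and ester cleavage by BBr3 removes the methyl ether, both benzyl ethers and the benzyl ester (benzyl cations trapped by pentamethylbenzene in a Friedel–Crafts sense) while the secondary cinnamate ester is not cleaved, and the strained aryl lactone is then saponified selectively at about pH 8 because a phenoxide leaves far more readily than the alkoxide of the cinnamate ester; the stereocentre is not involved.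

Compound list
1 | 3-methoxyphenylacetic acid | COc1cccc(CC(=O)O)c1 | starting material
2 | 2-(2-bromo-5-methoxyphenyl)acetic acid | OC(=O)Cc1cc(OC)ccc1Br | intermediate
3 | 4-bromo-7-methoxybenzofuran-2(3H)-one | O=C1Cc2c(Br)ccc(OC)c2O1 | intermediate
4 | (R)-danshensu, (R)-3-(3,4-dihydroxyphenyl)-2-hydroxypropanoic acid | O[C@H](Cc1ccc(O)c(O)c1)C(=O)O | starting material
5 | benzyl (R)-3-[3,4-bis(benzyloxy)phenyl]-2-hydroxypropanoate | O[C@H](Cc1ccc(OCc2ccccc2)c(OCc2ccccc2)c1)C(=O)OCc1ccccc1 | intermediate
6 | acryloyl chloride | C=CC(=O)Cl | starting material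
7 | benzyl (R)-2-(acryloyloxy)-3-[3,4-bis(benzyloxy)phenyl]propanoate | C=CC(=O)O[C@H](Cc1ccc(OCc2ccccc2)c(OCc2ccccc2)c1)C(=O)OCc1ccccc1 | intermediate
8 | benzyl (R)-3-[3,4-bis(benzyloxy)phenyl]-2-{[(E)-3-(7-methoxy-2-oxo-2,3-dihydrobenzofuran-4-yl)prop-2-enoyl]oxy}propanoate | O=C1Cc2c(/C=C/C(=O)O[C@H](Cc3ccc(OCc4ccccc4)c(OCc4ccccc4)c3)C(=O)OCc3ccccc3)ccc(OC)c2O1 | intermediate
9 | (R)-3-(3,4-dihydroxyphenyl)-2-{[(E)-3-(7-hydroxy-2-oxo-2,3-dihydrobenzofuran-4-yl)prop-2-enoyl]oxy}propanoic acid | O=C1Cc2c(/C=C/C(=O)O[C@H](Cc3ccc(O)c(O)c3)C(=O)O)ccc(O)c2O1 | intermediate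
10 | salvianolic acid D, (R)-2-{[(E)-3-[2-(carboxymethyl)-3,4-dihydroxyphenyl]prop-2-enoyl]oxy}-3-(3,4-dihydroxyphenyl)propanoic acid | O=C(O)Cc1c(/C=C/C(=O)O[C@H](Cc2ccc(O)c(O)c2)C(=O)O)ccc(O)c1O | target

Total step count: 6
Longest linear sequence: 4 steps (steps 1, 2, 5, 6 from compound 1; equally steps 3, 4, 5, 6 from compound 4)

Steps most likely to fail

1. Step 2. Metalation at the flanked C–H may be too slow for an arm without α-substituents, and the oxidant may instead decarboxylate the acid or oxidise the enolisable lactone further. The fallback sets out from 2 and comes back at 3, using known chemistry. Ortho C–H hydroxylation with aqueous H2O2, Pd(OAc)2 and a bidentate pyridone–carboxylic acid ligand at room temperature is established for phenylacetic acids without α-substituents. It should give 2-(6-bromo-2-hydroxy-3-methoxyphenyl)acetic acid F1, whose new oxygen comes from the peroxide and not from the carboxyl group. Heating with TsOH in toluene under azeotropic removal of water then closes the lactone 3 by ordinary esterification.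

2. Step 5. Base-induced enolisation of the aryl lactone may lead to Michael addition to the acrylate, self-condensation or ring opening faster than the coupling proceeds. The fallback sets out from 3 and comes back at 10, and opens the lactone before any palladium chemistry. Benzyl alcohol and K2CO3 in DMF should transesterify 3 to benzyl 2-(6-bromo-2-hydroxy-3-methoxyphenyl)acetate F2 (not isolated). BnBr added to the same flask should give benzyl 2-[2-(benzyloxy)-6-bromo-3-methoxyphenyl]acetate F3. Heck coupling of F3 with 7 under the conditions of step 5 should give benzyl (R)-2-{[(E)-3-{3-(benzyloxy)-2-[2-(benzyloxy)-2-oxoethyl]-4-methoxyphenyl}prop-2-enoyl]oxy}-3-[3,4-bis(benzyloxy)phenyl]propanoate F4. The BBr3 and C6HMe5 treatment and aqueous work-up of step 6 then give 10.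

3. Step 6. The Lewis acid may cleave or isomerise the cinnamate ester or benzylate the catechol rings, and the free catechols may oxidise in air during the lactone opening. The fallback sets out from 3 and comes back at 10. It moves the demethylation to the simple lactone, so that the last step is only a low-temperature debenzylation. BBr3 in CH2Cl2 should convert 3 into 4-bromo-7-hydroxybenzofuran-2(3H)-one F5. Benzyl alcohol and K2CO3 in DMF under N2 should open it to benzyl 2-(6-bromo-2,3-dihydroxyphenyl)acetate F6 (not isolated), and BnBr in the same flask should give benzyl 2-[2,3-bis(benzyloxy)-6-bromophenyl]acetate F7. Heck coupling with 7 as in step 5 should give benzyl (R)-2-{[(E)-3-{3,4-bis(benzyloxy)-2-[2-(benzyloxy)-2-oxoethyl]phenyl}prop-2-enoyl]oxy}-3-[3,4-bis(benzyloxy)phenyl]propanoate F8. BCl3 with C6HMe5 in CH2Cl2 at −78 to 0 °C, followed by the aqueous work-up of step 6, should remove all six benzyl groups and give 10.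

Further compounds
F1 | step 2 | 2-(6-bromo-2-hydroxy-3-methoxyphenyl)acetic acid | OC(=O)Cc1c(O)c(OC)ccc1Br
F2 | step 5 | benzyl 2-(6-bromo-2-hydroxy-3-methoxyphenyl)acetate | O=C(Cc1c(O)c(OC)ccc1Br)OCc1ccccc1
F3 | step 5 | benzyl 2-[2-(benzyloxy)-6-bromo-3-methoxyphenyl]acetate | O=C(Cc1c(OCc2ccccc2)c(OC)ccc1Br)OCc1ccccc1
F4 | step 5 | benzyl (R)-2-{[(E)-3-{3-(benzyloxy)-2-[2-(benzyloxy)-2-oxoethyl]-4-methoxyphenyl}prop-2-enoyl]oxy}-3-[3,4-bis(benzyloxy)phenyl]propanoate | O=C(Cc1c(OCc2ccccc2)c(OC)ccc1/C=C/C(=O)O[C@H](Cc1ccc(OCc2ccccc2)c(OCc2ccccc2)c1)C(=O)OCc1ccccc1)OCc1ccccc1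
F5 | step 6 | 4-bromo-7-hydroxybenzofuran-2(3H)-one | O=C1Cc2c(Br)ccc(O)c2O1
F6 | step 6 | benzyl 2-(6-bromo-2,3-dihydroxyphenyl)acetate | O=C(Cc1c(O)c(O)ccc1Br)OCc1ccccc1
F7 | step 6 | benzyl 2-[2,3-bis(benzyloxy)-6-bromophenyl]acetate | O=C(Cc1c(OCc2ccccc2)c(OCc2ccccc2)ccc1Br)OCc1ccccc1
F8 | step 6 | benzyl (R)-2-{[(E)-3-{3,4-bis(benzyloxy)-2-[2-(benzyloxy)-2-oxoethyl]phenyl}prop-2-enoyl]oxy}-3-[3,4-bis(benzyloxy)phenyl]propanoate | O=C(Cc1c(OCc2ccccc2)c(OCc2ccccc2)ccc1/C=C/C(=O)O[C@H](Cc1ccc(OCc2ccccc2)c(OCc2ccccc2)c1)C(=O)OCc1ccccc1)OCc1ccccc1
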